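## Structural features

The target is an elemanolide. A cyclohexane (C5–C10) is trans-fused at C6/C7 to an α-methylene-γ-butyrolactone (O–C6, C7–C11, C12=O, C11=C13). The ring carries five stereocentres: C5, C6, C7 and C8 are contiguous, and the quaternary C10 (methyl C14, vinyl C1=C2) is the neighbour of C5. In the chair, C4, O6, C11 and O8 are all equatorial and the C10 methyl is axial on the β face. C5 bears a 3-hydroxyprop-1-en-2-yl group (C4, C3, C15), and the 8α-oxygen is acylated by (Z)-2-(hydroxymethyl)but-2-enoic acid. The fragile groups are the exo-methylene lactone (a Michael acceptor, intolerant of strong base and of electron-transfer reagents), the (Z)-enoate (isomerises to E), the trans lactone (can migrate to O8 when the C8 hydroxyl is free under base) and two primary allylic alcohols. The real difficulty is twofold: the quaternary C10 beside the tertiary C5 in the right absolute sense, and the O6/C11/O8 triad. In that triad the C8 hydrogen must lie on the β face, syn to the axial methyl, which is the face hydride reagents avoid. The key step exploits the 1,3-relation of O6 and O8 across C7 together with the vicinal carbon substituents on C5 and C10. C6–C7–C8–C9 is a 1-alkoxy-3-silyloxy diene carrying the C11–C12 arm on C7, and C5=C10 is a trisubstituted keto ester, so one [4+2] event closes the ring and sets C5 and C10.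

The cycloaddition partners and their adduct are stereochemically self-consistent: the (E)-dienophile maps onto the (1R,2R) adduct, whose centres become C5 (R) and C10 (S) of the target. Two design points are changed:
- The diene carries a tert-butyldimethylsilyl instead of a trimethylsilyl enol ether, to survive the strongly acidic catalyst.
- The chemistry after the cycloaddition is rebuilt around two problems of the adduct: its C5–H is doubly activated (α to the acetyl, γ to the enone), and hydride reduction at C8 would give the wrong epimer.

## Logic of the disconnections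

39 is cut at the acyl C–O bond on O8 (and at two Si–O bonds, through 38) into the core alcohol 30 and the acid 36. The (Z)-enoate and the free allylic alcohols are the most fragile parts, so they come last. The forward step must acylate a hindered equatorial alcohol without Z to E isomerisation, with O15 masked and O8 free.

36 is cut at the bond between the alkene carbon and the carboxyl carbon, back to the vinyl iodide 34 and, through 33 and 32, to 31. The alkene geometry is then fixed by α-iodination of an (E)-enal. The forward carboxylation must keep that geometry (halogen–metal exchange with retention).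

30 is cut at C11=C13, through 29, to the saturated lactone 25. The exo-methylene group tolerates neither the strong bases nor the samarium reagent used earlier, so it is made after them. The forward step needs the lactone as the only enolisable site, hence silyl ethers on O8 and O15.

25 is cut at C4–C15, through 24 and the alkenyl triflate 23, to the methyl ketone 21. This reduces the C5 substituent to the acetyl group that the dienophile supplies. The forward step must enolise at the methyl group and not at C5, whose enolate would expel the C6 lactone oxygen.

21 is traced through 20 and 19 to the C8 ketone 18, cutting the C8–H bond, and 18 to its dimethyl ketal 17. The C8 carbinol is thus made on the rigid trans-lactone, where the equatorial alcohol is the thermodynamic one. The forward step must work against the steric bias, which calls for an electron-transfer reduction. Two ketals of different lability let C8 be unveiled before the acetyl.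

17 is cut at C1=C2 (back to the aldehyde 16) and, at the oxidation level, at the lactone (back to the triol 14). C1 and C12 then both descend from primary alcohols and the two ester groups of the adduct need no differentiation. The forward oxidation must touch primary alcohols only and must close the lactol on O6 alone.

14 is cut at C6–O and C7–H (syn hydration of C6=C7) to the ene diol 12, and 12 is returned through 11 and 10 to 9. Two stereocentres are removed and the cyclohexenone is regained. The forward hydroboration must place boron on C6 from the α face. C8 must be masked without moving the double bond, and the acetyl must be masked first to remove the acidity of C5–H.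

9 is cut at C9–C10 and C5–C6, through 8, into 4 and 7. The ring, the quaternary centre and the C5/C10 relation come from two achiral acyclic partners in one step. The demands are regiochemistry (ketone control), (E) geometry of 7 and enantiofacial control by the catalyst.

4 is cut at the enol O–Si bond and at the formyl C–C bond, through 3, to 1. 7 is cut at its C=C bond into 5 and 6. All three are commercial.

## Other disconnections considered

Alternative 1: The cut is C7–C11, with a transient C6–C11 bond. An ester-substituted rhodium carbenoid, generated from a diazoacetic ester, adds to the C6=C7 silyl enol ether A1 anti to the C8 silyloxy group and gives the siloxycyclopropane A2. Ring opening to the γ-keto ester, C6 reduction and lactonisation would follow.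
- In favour: the lactone arm is added last to a ring that already holds C5, C8 and C10, so C11/C12 are not carried through redox changes. The C8 oxygen exists before C7 is functionalised, so no C8 ketone reduction is needed; on that point it is better than the chosen plan. Donor–acceptor cyclopropane chemistry is dependable.
- Against: A1 requires enolisation of a C6 ketone towards C7 and not towards the more acidic allylic C5–H. The carbenoid must select the enol ether over two other alkenes. After ring opening C7 rests on protonation, and the C6 ketone must be reduced to the equatorial alcohol against the same axial C10 methyl (C6 is 1,3 to C10, as C8 is).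
- Comparison: it forms one C–C bond, no ring and no quaternary centre, so the carbocycle with C5/C10 must come from elsewhere. On the lactone assembly it is the equal of the chosen plan; on the skeleton it is weaker. Mechanistically both are well understood. In step count it is comparable once a route to A1 is added.

Alternative 2: The cuts are C10–C1 and C5–C4, followed by thermal scission of the second cyclobutane. Photoexcited enone A3 adds to the cyclobutene ester A4 and gives the photoadduct A5. Heating opens the bicyclo[2.2.0]hexane to the C10 vinyl group and the C5 propenoate arm.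
- In favour: the quaternary C10 and both unsaturated arms (with C15 at the ester level) arise in two operations from simple partners. This is clearly better than the chosen plan, which spends steps 7, 9, 10 and 14 to 17 on these groups.
- Against: the cis ring fusion places vinyl and the C4 arm cis, so C5 must be epimerised, and a cis-divinylcyclohexane is prone to Cope rearrangement. Only C6 is oxidised; the C7 arm and the C8 oxygen must be introduced on an unactivated part of the ring. The excited-state reaction offers no simple handle for absolute configuration, and its regiochemistry is less secure.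
- Comparison: structurally it is better for C1–C4, C10 and C15 and much weaker for O8 and C11–C13. Mechanistically, a triplet diradical pathway is less controllable than a catalysed ground-state cycloaddition. It has a short start, a long finish and a resolution.

Alternative 3: The cuts are C6–C7 and the lactone acyl C–O bond. In the acyclic aldehyde A6, the γ-carbon C7 of the 2-(methoxycarbonyl)allylboronate adds to the C6 aldehyde through a chair-like six-membered transition state. The alkene shifts to C11=C13 and the borate oxygen lactonises onto C12, giving the bis-silylated lactone A7.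
- In favour: carbocycle, C6, C7 and the complete exo-methylene lactone form in one operation, with O8 and both side arms already present. A7 is two or three steps from the target, so the endgame is shorter than in the chosen plan and avoids both the late methylenation and the C8 reduction. The C6/C7 relation follows from a closed transition state and is as secure as the syn hydroboration used here.
- Against: the hard part moves into A6. C5 is α to the aldehyde and allylic (easily epimerised or conjugated), C10 is quaternary, and C8 must be set by acyclic stereocontrol over many steps. The ring closure joins two hindered carbons, and 2-alkoxycarbonyl allylboronates need acid or heat.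
- Comparison: the chosen plan sets the C5/C10 pair, the most expensive part of A6, in one catalytic, stereospecific step from trivial materials. After the key step the alternative is better; before it the chosen plan is better. The alternative concentrates risk late, on a precious intermediate.

Key step: step 4

Convention: locants C1–C15 are those of the elemane skeleton used above; β is the ring face carrying the C10 methyl group, α the opposite face.
Assumption: the route is written for the oxazaborolidinium enantiomer that, bound to the ketone, delivers the (1R,2R) adduct.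

Step 1
Reactants: 1 methyl levulinate
Product: 3 methyl (E)-3-(methoxymethylidene)-4-oxopentanoate, via sodium formyl enolate 2 (not isolated)
Conditions: NaOMe, HCO2Me, Et2O, 0 °C to rt; then (MeO)2SO2, DMF, rt
Reagents that add atoms: methyl formate, COC=O; dimethyl sulfate, COS(=O)(=O)OC
Why: Claisen formylation at the methylene next to the ketone (the more substituted, more stable β-keto aldehyde enolate, as with butanone), then O-methylation of the formyl oxygen by a hard alkylating agent; the (E) vinylogous ester (methoxy anti to acetyl) is the thermodynamic isomer and the geometry the diene needs.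

Step 2
Reactants: 3 methyl (E)-3-(methoxymethylidene)-4-oxopentanoate
Product: 4 methyl (E)-4-(tert-butyldimethylsilyloxy)-3-(methoxymethylidene)pent-4-enoate
Conditions: t-BuMe2SiOSO2CF3, Et3N, Et2O, 0 °C
Reagents that add atoms: tert-butyldimethylsilyl trifluoromethanesulfonate, CC(C)(C)[Si](C)(C)OS(=O)(=O)C(F)(F)F
Why: Soft enolisation and O-silylation of the vinylogous ester, the standard entry to 1-alkoxy-3-silyloxy dienes; the acetyl methyl is the only enolisable ketone position and the ester is not silylated under these conditions; the bulkier silyl group replaces trimethylsilyl so that the diene survives the acidic catalyst of step 4.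

Step 3
Reactants: 5 methyl pyruvate; 6 1-(triphenylphosphoranylidene)propan-2-one
Product: 7 methyl (E)-2-methyl-4-oxopent-2-enoate
Conditions: CH2Cl2, rt
Reagents that add atoms: none
Why: Wittig olefination of the ketone carbonyl of an α-keto ester by a stabilised acyl ylide; the isomer with acetyl and ester trans should predominate and is purified before use.

Step 4
Reactants: 4 methyl (E)-4-(tert-butyldimethylsilyloxy)-3-(methoxymethylidene)pent-4-enoate; 7 methyl (E)-2-methyl-4-oxopent-2-enoate
Product: 9 methyl (1R,2R)-2-acetyl-4-(2-methoxy-2-oxoethyl)-1-methyl-5-oxocyclohex-3-ene-1-carboxylate, via silyl enol ether cycloadduct 8 (not isolated)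
Conditions: B-(2-methylphenyl) oxazaborolidine of α,α-diphenylprolinol, activated by HN(SO2CF3)2 (20 mol %, the catalyst enantiomer that gives (1R,2R)-9), CH2Cl2, −78 to −40 °C; then CF3CO2H, CH2Cl2, 0 °C
Reagents that add atoms: none
Why: Normal-demand Diels–Alder reaction of a 1-alkoxy-3-silyloxy diene with a Lewis-acid-bound enone, the closest known type being oxazaborolidinium-catalysed cycloadditions of such dienes with ene-dicarbonyl dienophiles. The cationic boron binds the more basic ketone oxygen of 7, so the carbon β to the ketone (C10) is the electrophilic terminus; the nucleophilic methylene terminus C9 of 4 bonds to it while the methoxy-bearing terminus C6 closes on C5, in a concerted but asynchronous event. The one cyclohexene ring is closed by an intermolecular suprafacial [4+2] addition that forms both σ bonds at once. The C5/C10 relation is stereospecific: acetyl and ester are trans in (E)-7 and stay trans, which places acetyl cis to the methyl group. The absolute configuration at C5 and C10 comes from the catalyst, which shields one face of the bound enone; the C6 stereocentre of 8 is transient. Acid work-up expels methanol and the silyl group to give the C6=C7–C8 enone. The step needs regioselectivity (secured by ketone-over-ester coordination and by the polarisation of the diene) and face selectivity (secured by the catalyst). Because C5–H of 9 is α to the acetyl and γ to the enone, 9 is taken directly into step 5.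

Step 5
Reactants: 9 Diels–Alder enone
Product: 10 enone with the acetyl group as 2-methyl-1,3-dioxolane (5β-dioxolanyl and 10β-methyl)
Conditions: Me3SiOCH2CH2OSiMe3, Me3SiOSO2CF3 (cat.), CH2Cl2, −78 °C
Reagents that add atoms: 1,2-bis(trimethylsilyloxy)ethane, C[Si](C)(C)OCCO[Si](C)(C)C
Why: Silyl-triflate-catalysed ketalisation with the bis-silyl ether of the diol, in which a saturated ketone reacts far faster than a conjugated α-substituted enone; the conditions are aprotic, non-basic and cold, so the epimerisable C5 centre is kept and C5–H is afterwards no longer α to a carbonyl.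

Step 6
Reactants: 10 enone dioxolane
Product: 11 bis-ketal diester (C8 dimethyl ketal with C6=C7 unchanged)
Conditions: MeOSiMe3, Me3SiOSO2CF3 (cat.), CH2Cl2, −78 to −30 °C; Et3N quench
Reagents that add atoms: methoxytrimethylsilane, CO[Si](C)(C)C
Why: The same kinetic ketalisation converts the enone carbonyl into its dimethyl ketal without migration of the double bond; C8 becomes a non-stereogenic group that is inert to hydride and borane and that can later be hydrolysed in the presence of the dioxolane, which as a cyclic ketal does not exchange into the acyclic one.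

Step 7
Reactants: 11 bis-ketal diester
Product: 12 ene diol (10α-hydroxymethyl and 7-(2-hydroxyethyl))
Conditions: LiAlH4, THF, 0 °C to rt
Reagents that add atoms: none
Why: Hydride reduction of both esters to primary alcohols; the ketals and the trisubstituted alkene are inert and no other carbonyl is present, so the two ester groups need no differentiation.

Step 8
Reactants: 12 ene diol
Product: 14 triol (6α-hydroxy and 7α-H), via C6 alkylborane 13 (not isolated)
Conditions: BH3·THF, THF, 0 °C to rt; then NaOH, H2O2, 0 °C to rt
Reagents that add atoms: hydrogen peroxide, OO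
Why: Hydroboration–oxidation: boron goes to the less substituted C6 and hydrogen to C7 in a syn addition on the α face, anti to the bulky 5β-dioxolanyl group next to the boron-bearing carbon and possibly assisted by delivery from the α-oriented C10 alkoxyborane. Oxidation with retention gives the 6α-alcohol and the 7α-hydrogen, so the trans relation of O6 and the C7 arm is fixed by mechanism.

Step 9
Reactants: 14 triol
Product: 16 lactone aldehyde (trans-fused 6α,12-olide with 10α-formyl), via lactol aldehyde 15 (not isolated)
Conditions: TEMPO (cat.), PhI(OAc)2, NaHCO3, CH2Cl2, rt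
Reagents that add atoms: none
Why: Nitroxyl-catalysed oxidation selective for primary alcohols: the C12 aldehyde closes on the 6α-hydroxyl and the lactol is oxidised on to the γ-lactone (oxidative lactonisation of a 1,4-diol), while the neopentyl C10 carbinol stops at the non-enolisable aldehyde; the buffer protects the dimethyl ketal.

Step 10
Reactants: 16 lactone aldehyde
Product: 17 vinyl lactone (10α-vinyl)
Conditions: Ph3PCH3Br, KOt-Bu, THF, 0 °C
Reagents that add atoms: methyltriphenylphosphonium bromide, C[P+](c1ccccc1)(c1ccccc1)c1ccccc1.[Br-]
Why: Wittig methylenation of an aldehyde that has no α-hydrogen; at 0 °C the ylide reacts with the aldehyde much faster than with the lactone, and both ketals are base-stable.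

Step 11
Reactants: 17 vinyl lactone
Product: 18 keto lactone (8-oxo)
Conditions: pyridinium p-toluenesulfonate (cat.), acetone/H2O, rt
Reagents that add atoms: water, O
Why: Mild acid hydrolysis; an acyclic dimethyl ketal is cleaved far faster than the hindered dioxolane, and the conditions are too mild to enolise the new ketone, so C7 keeps its configuration.

Step 12
Reactants: 18 keto lactone
Product: 19 hydroxy lactone (8α-hydroxy)
Conditions: SmI2, H2O, THF, 0 °C
Reagents that add atoms: none
Why: Electron-transfer (dissolving-metal type) reduction of the ketone: protonation of the ketyl-derived organosamarium should give the thermodynamically preferred equatorial 8α-alcohol, whereas hydride reagents would enter from the open α face (the axial C10 methyl blocks the β face) and give the 8β epimer. The five-membered lactone, the ketal and the vinyl group are not reduced by SmI2 in wet THF.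

Step 13
Reactants: 19 hydroxy lactone
Product: 20 8α-tert-butyldimethylsilyl ether
Conditions: t-BuMe2SiOSO2CF3, 2,6-lutidine, CH2Cl2, −78 to 0 °C
Reagents that add atoms: tert-butyldimethylsilyl trifluoromethanesulfonate, CC(C)(C)[Si](C)(C)OS(=O)(=O)C(F)(F)F
Why: Silylation of the secondary alcohol; it blocks migration of the lactone to O8 and protects the alcohol from the strong bases of steps 15 and 18.

Step 14
Reactants: 20 8α-silyl ether
Product: 21 methyl ketone (5β-acetyl)
Conditions: pyridinium p-toluenesulfonate, acetone/H2O, 60 °C
Reagents that add atoms: water, O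
Why: Acid-catalysed hydrolysis of the dioxolane under conditions that a secondary tert-butyldimethylsilyl ether and the lactone tolerate; the medium is never basic, so the β-acyloxy ketone does not eliminate.

Step 15
Reactants: 21 methyl ketone
Product: 23 alkenyl triflate (5β-[1-(trifluoromethanesulfonyloxy)ethenyl]), via potassium enolate 22 (not isolated)
Conditions: KN(SiMe3)2, THF, −78 °C; then N-(5-chloropyridin-2-yl)bis(trifluoromethanesulfonyl)imide, −78 °C
Reagents that add atoms: N-(5-chloropyridin-2-yl)bis(trifluoromethanesulfonyl)imide, FC(F)(F)S(=O)(=O)N(c1ccc(Cl)cn1)S(=O)(=O)C(F)(F)F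
Why: Kinetic deprotonation of the methyl ketone at the unhindered methyl group, not at the tertiary C5–H or the less acidic lactone α-position, then O-triflation with a reagent reactive at −78 °C; cold, immediate trapping prevents equilibration to the C5 enolate, which would expel the C6 lactone oxygen, and acyl transfer from the lactone to the enolate carbon.

Step 16
Reactants: 23 alkenyl triflate
Product: 24 allylic alcohol (5β-(3-hydroxyprop-1-en-2-yl))
Conditions: Bu3SnCH2OH, Pd(PPh3)4 (10 mol %), LiCl, 1,4-dioxane, 90 °C
Reagents that add atoms: (tributylstannyl)methanol, CCCC[Sn](CCCC)(CCCC)CO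
Why: Stille coupling of an alkenyl triflate with a hydroxymethylstannane on zerovalent palladium, with chloride assisting transmetalation; the hydroxymethyl group transfers in preference to butyl and no stereocentre is involved.

Step 17
Reactants: 24 allylic alcohol
Product: 25 15-O-tert-butyldiphenylsilyl ether
Conditions: t-BuPh2SiCl, imidazole, CH2Cl2, 0 °C to rt
Reagents that add atoms: tert-butyl(chloro)diphenylsilane, CC(C)(C)[Si](Cl)(c1ccccc1)c1ccccc1
Why: Silylation of the primary alcohol; this silyl group is chosen because it withstands the acidic fluoride that later removes the C8 silyl ether.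

Step 18
Reactants: 25 15-O-silyl lactone
Product: 29 α-methylene lactone (C11=C13), via lactone lithium enolate 26 (not isolated), via C11 dimethylaminomethyl lactone 27 (not isolated), via trimethylammonium iodide 28 (not isolated)
Conditions: LiN(i-Pr)2, THF, −78 °C; CH2=NMe2+ I−, −78 °C to rt; then MeI, rt; then aq. NaHCO3, EtOAc, rt
Reagents that add atoms: dimethylmethylideneammonium iodide, C=[N+](C)C.[I-]
Why: α-Methylenation of the lactone by a Mannich reaction of its enolate, exhaustive N-methylation and Hofmann-type β-elimination of trimethylamine; the lactone is the only enolisable group and the transient C11 stereocentre disappears.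

Step 19
Reactants: 29 α-methylene lactone
Product: 30 8α-alcohol (O15 still silylated)
Conditions: HF (48 % aq.), MeCN, 0 °C
Reagents that add atoms: none
Why: Acidic fluoride cleaves a secondary tert-butyldimethylsilyl ether much faster than a primary tert-butyldiphenylsilyl ether, and the non-nucleophilic, non-basic medium leaves the exo-methylene lactone and the ring fusion untouched.

Step 20
Reactants: 31 (E)-but-2-enal
Product: 32 (Z)-2-iodobut-2-enal
Conditions: I2, K2CO3, 4-(dimethylamino)pyridine (cat.), THF/H2O, rt
Reagents that add atoms: iodine, II
Why: Amine-mediated α-iodination of an enal (conjugate addition of the amine, iodination of the enolate, elimination); the methyl group stays anti to the formyl group, which gives the (Z)-iodide.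

Step 21
Reactants: 32 (Z)-2-iodobut-2-enal
Product: 33 (Z)-2-iodobut-2-en-1-ol
Conditions: NaBH4, CeCl3·7H2O, MeOH, 0 °C
Reagents that add atoms: none
Why: Luche 1,2-reduction of the enal; the alkene geometry and the C–I bond are unaffected.

Step 22
Reactants: 33 (Z)-2-iodobut-2-en-1-ol
Product: 34 tert-butyl{[(Z)-2-iodobut-2-en-1-yl]oxy}diphenylsilane
Conditions: t-BuPh2SiCl, imidazole, CH2Cl2, rt
Reagents that add atoms: tert-butyl(chloro)diphenylsilane, CC(C)(C)[Si](Cl)(c1ccccc1)c1ccccc1
Why: Standard silylation of a primary alcohol; the same silyl group as on O15 allows one final deprotection.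

Step 23
Reactants: 34 silylated vinyl iodide
Product: 36 (Z)-2-[(tert-butyldiphenylsilyloxy)methyl]but-2-enoic acid, via vinyllithium 35 (not isolated)
Conditions: t-BuLi (2.1 equiv), Et2O, −78 °C; CO2; then 1 M HCl
Reagents that add atoms: carbon dioxide, O=C=O
Why: Iodine–lithium exchange with retention of alkene configuration at −78 °C and carboxylation; the carboxyl group takes the place of iodine, cis to the methyl group, which is the (Z)-acid of the target side chain. Immediate quenching at −78 °C avoids silyl migration or loss of silanolate.

Step 24
Reactants: 30 8α-alcohol; 36 (Z)-2-[(tert-butyldiphenylsilyloxy)methyl]but-2-enoic acid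
Product: 38 bis-silylated target, via mixed trichlorobenzoic anhydride 37 (not isolated)
Conditions: 36, 2,4,6-trichlorobenzoyl chloride, Et3N, toluene, rt; then 30, 4-(dimethylamino)pyridine, toluene, rt to 40 °C
Reagents that add atoms: none
Why: Yamaguchi esterification: the mixed anhydride acylates the hindered equatorial alcohol, and these conditions are the ones known to transfer angelate-type acyl groups with little Z to E isomerisation; C8 keeps its configuration because the C8–O bond is not broken.

Step 25
Reactants: 38 bis-silylated target
Product: 39 CNP0111202.1, (3aR,4S,6S,7R,7aR)-6-ethenyl-7-(3-hydroxyprop-1-en-2-yl)-6-methyl-3-methylidene-2-oxooctahydro-1-benzofuran-4-yl (2Z)-2-(hydroxymethyl)but-2-enoate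
Conditions: HF·pyridine, pyridine/THF, 0 °C to rt
Reagents that add atoms: none
Why: Buffered fluoride removes both primary silyl ethers without base, so no conjugate addition to the exo-methylene lactone, no alkene isomerisation and no lactone migration are expected.

Compound list

1 | methyl levulinate (methyl 4-oxopentanoate) | CC(=O)CCC(=O)OC | starting material
2 | sodium enolate of methyl 3-formyl-4-oxopentanoate | [Na+].[O-]C=C(CC(=O)OC)C(C)=O | intermediate
3 | methyl (E)-3-(methoxymethylidene)-4-oxopentanoate | CO/C=C(/C(C)=O)CC(=O)OC | intermediate
4 | methyl (E)-4-(tert-butyldimethylsilyloxy)-3-(methoxymethylidene)pent-4-enoate | CO/C=C(CC(=O)OC)/C(=C)O[Si](C)(C)C(C)(C)C | intermediate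
5 | methyl pyruvate | CC(=O)C(=O)OC | starting material
6 | 1-(triphenylphosphoranylidene)propan-2-one | CC(=O)C=P(c1ccccc1)(c1ccccc1)c1ccccc1 | starting material
7 | methyl (E)-2-methyl-4-oxopent-2-enoate | CC(=O)/C=C(\C)C(=O)OC | intermediate
8 | methyl 2-acetyl-5-(tert-butyldimethylsilyloxy)-3-methoxy-4-(2-methoxy-2-oxoethyl)-1-methylcyclohex-4-ene-1-carboxylate (acetyl cis to the ring methyl; methoxy-bearing carbon transient) | COC(=O)[C@]1(C)CC(O[Si](C)(C)C(C)(C)C)=C(CC(=O)OC)C(OC)[C@H]1C(C)=O | intermediate
9 | methyl (1R,2R)-2-acetyl-4-(2-methoxy-2-oxoethyl)-1-methyl-5-oxocyclohex-3-ene-1-carboxylate | COC(=O)[C@]1(C)CC(=O)C(CC(=O)OC)=C[C@H]1C(C)=O | intermediate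
10 | methyl 4-(2-methoxy-2-oxoethyl)-1-methyl-2-(2-methyl-1,3-dioxolan-2-yl)-5-oxocyclohex-3-ene-1-carboxylate (5β-dioxolanyl, 10β-methyl, 10α-ester) | COC(=O)[C@]1(C)CC(=O)C(CC(=O)OC)=C[C@H]1C2(C)OCCO2 | intermediate
11 | methyl 5,5-dimethoxy-4-(2-methoxy-2-oxoethyl)-1-methyl-2-(2-methyl-1,3-dioxolan-2-yl)cyclohex-3-ene-1-carboxylate (configuration as 10) | COC(=O)[C@]1(C)CC(OC)(OC)C(CC(=O)OC)=C[C@H]1C2(C)OCCO2 | intermediate
12 | 2-[4-(hydroxymethyl)-6,6-dimethoxy-4-methyl-3-(2-methyl-1,3-dioxolan-2-yl)cyclohex-1-en-1-yl]ethanol (10α-CH2OH, 10β-CH3, 5β-dioxolanyl) | OC[C@]1(C)CC(OC)(OC)C(CCO)=C[C@H]1C2(C)OCCO2 | intermediate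
13 | C6 alkylborane of 12 (6α-boryl, 7α-H; drawn as the monoalkylborane with free hydroxyl groups) | OC[C@]1(C)CC(OC)(OC)[C@@H](CCO)[C@H](B)[C@H]1C2(C)OCCO2 | intermediate
14 | 2-(2-hydroxyethyl)-5-(hydroxymethyl)-3,3-dimethoxy-5-methyl-6-(2-methyl-1,3-dioxolan-2-yl)cyclohexan-1-ol (6α-OH, 7α-H, 10α-CH2OH, 5β-dioxolanyl) | OC[C@]1(C)CC(OC)(OC)[C@@H](CCO)[C@H](O)[C@H]1C2(C)OCCO2 | intermediate
15 | lactol aldehyde (6α,12-lactol, 10α-formyl; C12 configuration undefined) | O=C[C@]1(C)CC(OC)(OC)[C@H]2CC(O)O[C@@H]2[C@H]1C3(C)OCCO3 | intermediate
16 | lactone aldehyde: trans-fused 6α,12-olide with 8,8-dimethoxy, 10α-formyl, 10β-methyl, 5β-(2-methyl-1,3-dioxolan-2-yl) | O=C[C@]1(C)CC(OC)(OC)[C@H]2CC(=O)O[C@@H]2[C@H]1C3(C)OCCO3 | intermediate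
17 | vinyl lactone: as 16 with 10α-ethenyl | C=C[C@]1(C)CC(OC)(OC)[C@H]2CC(=O)O[C@@H]2[C@H]1C3(C)OCCO3 | intermediate
18 | keto lactone: 8-oxo-6α,12-olide with 10α-ethenyl, 10β-methyl, 5β-(2-methyl-1,3-dioxolan-2-yl) | C=C[C@]1(C)CC(=O)[C@H]2CC(=O)O[C@@H]2[C@H]1C3(C)OCCO3 | intermediate
19 | hydroxy lactone: 8α-hydroxy-6α,12-olide (otherwise as 18) | C=C[C@]1(C)C[C@H](O)[C@H]2CC(=O)O[C@@H]2[C@H]1C3(C)OCCO3 | intermediate
20 | 8α-(tert-butyldimethylsilyloxy)-6α,12-olide with 5β-(2-methyl-1,3-dioxolan-2-yl) | C=C[C@]1(C)C[C@H](O[Si](C)(C)C(C)(C)C)[C@H]2CC(=O)O[C@@H]2[C@H]1C3(C)OCCO3 | intermediate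
21 | 5β-acetyl-8α-(tert-butyldimethylsilyloxy)-6α,12-olide | C=C[C@]1(C)C[C@H](O[Si](C)(C)C(C)(C)C)[C@H]2CC(=O)O[C@@H]2[C@H]1C(C)=O | intermediate
22 | potassium enolate of 21 (terminal, at the acetyl methyl) | C=C[C@]1(C)C[C@H](O[Si](C)(C)C(C)(C)C)[C@H]2CC(=O)O[C@@H]2[C@H]1C(=C)[O-].[K+] | intermediate
23 | alkenyl triflate: 5β-[1-(trifluoromethanesulfonyloxy)ethenyl]-8α-(tert-butyldimethylsilyloxy)-6α,12-olide | C=C[C@]1(C)C[C@H](O[Si](C)(C)C(C)(C)C)[C@H]2CC(=O)O[C@@H]2[C@H]1C(=C)OS(=O)(=O)C(F)(F)F | intermediate
24 | 5β-(3-hydroxyprop-1-en-2-yl)-8α-(tert-butyldimethylsilyloxy)-6α,12-olide | C=C[C@]1(C)C[C@H](O[Si](C)(C)C(C)(C)C)[C@H]2CC(=O)O[C@@H]2[C@H]1C(=C)CO | intermediate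
25 | 15-O-tert-butyldiphenylsilyl ether of 24 | C=C[C@]1(C)C[C@H](O[Si](C)(C)C(C)(C)C)[C@H]2CC(=O)O[C@@H]2[C@H]1C(=C)CO[Si](c3ccccc3)(c4ccccc4)C(C)(C)C | intermediate
26 | lithium enolate of lactone 25 | C=C[C@]1(C)C[C@H](O[Si](C)(C)C(C)(C)C)[C@H]2C=C([O-])O[C@@H]2[C@H]1C(=C)CO[Si](c3ccccc3)(c4ccccc4)C(C)(C)C.[Li+] | intermediate
27 | 11-(dimethylaminomethyl) lactone (C11 configuration undefined and inconsequential) | C=C[C@]1(C)C[C@H](O[Si](C)(C)C(C)(C)C)[C@H]2C(CN(C)C)C(=O)O[C@@H]2[C@H]1C(=C)CO[Si](c3ccccc3)(c4ccccc4)C(C)(C)C | intermediate
28 | trimethylammonium iodide of 27 | C=C[C@]1(C)C[C@H](O[Si](C)(C)C(C)(C)C)[C@H]2C(C[N+](C)(C)C)C(=O)O[C@@H]2[C@H]1C(=C)CO[Si](c3ccccc3)(c4ccccc4)C(C)(C)C.[I-] | intermediate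
29 | α-methylene lactone with 8α-OSi(t-Bu)Me2 and 15-OSi(t-Bu)Ph2 | C=C[C@]1(C)C[C@H](O[Si](C)(C)C(C)(C)C)[C@H]2C(=C)C(=O)O[C@@H]2[C@H]1C(=C)CO[Si](c3ccccc3)(c4ccccc4)C(C)(C)C | intermediate
30 | α-methylene lactone with free 8α-OH and 15-OSi(t-Bu)Ph2 | C=C[C@]1(C)C[C@H](O)[C@H]2C(=C)C(=O)O[C@@H]2[C@H]1C(=C)CO[Si](c3ccccc3)(c4ccccc4)C(C)(C)C | intermediate
31 | (E)-but-2-enal | C/C=C/C=O | starting material
32 | (Z)-2-iodobut-2-enal | C/C=C(\I)C=O | intermediate
33 | (Z)-2-iodobut-2-en-1-ol | C/C=C(\I)CO | intermediate
34 | tert-butyl{[(Z)-2-iodobut-2-en-1-yl]oxy}diphenylsilane | C/C=C(\I)CO[Si](c1ccccc1)(c1ccccc1)C(C)(C)C | intermediate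
35 | (E)-configured vinyllithium from 34 (lithium in place of iodine, geometry retained) | C/C=C(\[Li])CO[Si](c1ccccc1)(c1ccccc1)C(C)(C)C | intermediate
36 | (Z)-2-[(tert-butyldiphenylsilyloxy)methyl]but-2-enoic acid | C/C=C(\C(=O)O)CO[Si](c1ccccc1)(c1ccccc1)C(C)(C)C | intermediate
37 | mixed anhydride of 36 with 2,4,6-trichlorobenzoic acid | C/C=C(\C(=O)OC(=O)c1c(Cl)cc(Cl)cc1Cl)CO[Si](c2ccccc2)(c2ccccc2)C(C)(C)C | intermediate
38 | bis(tert-butyldiphenylsilyl) ether of the target (both primary hydroxyl groups silylated) | C=C[C@]1(C)C[C@H](OC(=O)/C(=C\C)CO[Si](c3ccccc3)(c4ccccc4)C(C)(C)C)[C@H]2C(=C)C(=O)O[C@@H]2[C@H]1C(=C)CO[Si](c5ccccc5)(c6ccccc6)C(C)(C)C | intermediate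
39 | CNP0111202.1, (3aR,4S,6S,7R,7aR)-6-ethenyl-7-(3-hydroxyprop-1-en-2-yl)-6-methyl-3-methylidene-2-oxooctahydro-1-benzofuran-4-yl (2Z)-2-(hydroxymethyl)but-2-enoate | C=C[C@]1(C)C[C@H](OC(=O)/C(=C\C)CO)[C@H]2C(=C)C(=O)O[C@@H]2[C@H]1C(=C)CO | target

Total step count: 25. Longest linear sequence: 20 steps (steps 1, 2, 4 to 19, 24 and 25).

Least certain steps

Step 4 (key step). The most likely failures are:
- a stepwise Mukaiyama–Michael addition that stops before ring closure;
- protodesilylation of the diene by the acidic catalyst;
- slow reaction at the fully substituted C10 terminus;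
- weak face discrimination, because the dienophile is trisubstituted and has two coordinating carbonyl groups.

Fallback, with the chirality moved from the catalyst to the diene and no Lewis acid: 3 is heated with trans-2,5-diphenylpyrrolidine (used as whichever enantiomer leads to (1R,2R)-9; exchange of methoxide for the amine) to give the vinylogous amide F1. Silylation with t-BuMe2SiOSO2CF3 and Et3N gives the 1-amino-3-silyloxy diene F2. F2 reacts thermally with 7 in toluene to give the amino cycloadduct F3, and dilute HF in MeCN eliminates the amine and the silyl group. The route is rejoined at 9.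

Step 12. The electron-transfer reduction may fail to reach full thermodynamic control (partial formation of the axial alcohol), or the samarium alkoxide may trigger lactone migration or β-elimination at the β-acyloxy ketone. Fallback by kinetic reduction and inversion: 18 is reduced with LiBH(s-Bu)3 in THF at −78 °C from the open α face to the 8β-alcohol F4. A Mitsunobu reaction (PPh3, diisopropyl azodicarboxylate, 4-nitrobenzoic acid) inverts C8 to the 8α 4-nitrobenzoate F5. Mild cleavage with NaN3 in MeOH returns to 19.

Step 8 (with step 6 before it). The hindered trisubstituted alkene may add borane sluggishly, the borane may attack the allylic dimethyl ketal, or the ketalisation of step 6 may move the double bond. Fallback that bypasses steps 6 to 8: 10 is epoxidised with t-BuOOH and 1,8-diazabicyclo[5.4.0]undec-7-ene anti to the C5 substituent to the 6α,7α-epoxy ketone F6. SmI2 in THF/MeOH at −90 °C opens it to the β-hydroxy ketone F7, whose C7 centre settles by protonation in the equatorial arrangement. Ketalisation with MeOSiMe3 and Me3SiOSO2CF3 gives the hydroxy dimethyl ketal F8, and LiAlH4 reduces both esters. The route is rejoined at 14. In this fallback C7 rests on thermodynamic protonation, not on a syn addition.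

Step 15. The kinetic enolate may equilibrate to the C5 enolate, with loss of the C6 lactone oxygen, or its carbon may attack the lactone carbonyl. Fallback without any enolate: 21 is methylenated under non-basic conditions (Zn, CH2Br2, TiCl4, THF/CH2Cl2) to the isopropenyl lactone F9. Allylic hydroxylation of its methyl group with SeO2 (cat.) and t-BuOOH in CH2Cl2 rejoins the route at 24.

Step 24. Reversible conjugate addition of the acylation catalyst to the activated acyl species may isomerise the (Z)-alkene, and acyl transfer to the hindered C8 hydroxyl may be slow. Fallback that never forms an activated carboxylic acid derivative: 30 and an excess of 34 are combined under CO (1 atm) with Pd(OAc)2, PPh3 and Et3N in DMF. This is an alkoxycarbonylation in which the acyl-palladium species keeps the alkene geometry and is intercepted by the C8 alcohol. It gives 38 directly and creates no new compound (entry F0).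

Further compounds

F1 | step 4 | methyl (E)-3-[(trans-2,5-diphenylpyrrolidin-1-yl)methylidene]-4-oxopentanoate (one enantiomer; pyrrolidine stereocentres left unspecified in the SMILES of F1 to F3) | CC(=O)/C(CC(=O)OC)=C/N1C(c2ccccc2)CCC1c1ccccc1
F2 | step 4 | methyl (E)-4-(tert-butyldimethylsilyloxy)-3-[(trans-2,5-diphenylpyrrolidin-1-yl)methylidene]pent-4-enoate | C=C(O[Si](C)(C)C(C)(C)C)/C(CC(=O)OC)=C/N1C(c2ccccc2)CCC1c1ccccc1
F3 | step 4 | amino cycloadduct (as 8 with the pyrrolidinyl group in place of methoxy) | COC(=O)[C@]1(C)CC(O[Si](C)(C)C(C)(C)C)=C(CC(=O)OC)C(N2C(c3ccccc3)CCC2c2ccccc2)[C@H]1C(C)=O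
F4 | step 12 | 8β-hydroxy-6α,12-olide (C8 epimer of 19) | C=C[C@]1(C)C[C@@H](O)[C@H]2CC(=O)O[C@@H]2[C@H]1C3(C)OCCO3
F5 | step 12 | 8α-(4-nitrobenzoyloxy)-6α,12-olide | C=C[C@]1(C)C[C@H](OC(=O)c4ccc(cc4)[N+](=O)[O-])[C@H]2CC(=O)O[C@@H]2[C@H]1C3(C)OCCO3
F6 | step 8 | 6α,7α-epoxy ketone from 10 | COC(=O)[C@]1(C)CC(=O)[C@]2(CC(=O)OC)O[C@@H]2[C@H]1C3(C)OCCO3
F7 | step 8 | 6α-hydroxy-8-oxo diester (7α-H) | COC(=O)[C@]1(C)CC(=O)[C@@H](CC(=O)OC)[C@H](O)[C@H]1C3(C)OCCO3
F8 | step 8 | 6α-hydroxy-8,8-dimethoxy diester (7α-H) | COC(=O)[C@]1(C)CC(OC)(OC)[C@@H](CC(=O)OC)[C@H](O)[C@H]1C3(C)OCCO3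
F9 | step 15 | 5β-isopropenyl-8α-(tert-butyldimethylsilyloxy)-6α,12-olide | C=C[C@]1(C)C[C@H](O[Si](C)(C)C(C)(C)C)[C@H]2CC(=O)O[C@@H]2[C@H]1C(C)=C
F0 | step 24 | none | none
A1 | alternative 1 | C6 silyl enol ether (C6=C7) with 8α-OSi(t-Bu)Me2 and 15-OSi(t-Bu)Ph2 | C=C[C@]1(C)C[C@H](O[Si](C)(C)C(C)(C)C)C=C(O[Si](C)(C)C)[C@H]1C(=C)CO[Si](c2ccccc2)(c3ccccc3)C(C)(C)C
A2 | alternative 1 | 2-siloxycyclopropanecarboxylate fused at C6–C7 | C=C[C@]1(C)C[C@H](O[Si](C)(C)C(C)(C)C)[C@H]2[C@H](C(=O)OCC)[C@@]2(O[Si](C)(C)C)[C@H]1C(=C)CO[Si](c1ccccc1)(c1ccccc1)C(C)(C)C
A3 | alternative 2 | 3-methylcyclohex-2-en-1-one | CC1=CC(=O)CCC1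
A4 | alternative 2 | methyl cyclobut-1-ene-1-carboxylate | COC(=O)C1=CCC1
A5 | alternative 2 | head-to-head cis-anti-cis photoadduct | COC(=O)[C@]12CC[C@H]1[C@]3(C)CCCC(=O)[C@H]23
A6 | alternative 3 | acyclic C6 aldehyde carrying the (Z)-2-(methoxycarbonyl)allyl pinacol boronate | O=C[C@@H](C(=C)CO[Si](C)(C)C(C)(C)C)[C@](C)(C=C)C[C@H](O[Si](CC)(CC)CC)/C=C(/CB1OC(C)(C)C(C)(C)O1)C(=O)OC
A7 | alternative 3 | bis-silylated trans-fused α-methylene lactone | C=C[C@]1(C)C[C@H](O[Si](CC)(CC)CC)[C@H]2C(=C)C(=O)O[C@@H]2[C@H]1C(=C)CO[Si](C)(C)C(C)(C)C
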